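All runs were generated by integration from invented constants; noise was put on by code.

Start with the late rows of east. You want the largest amount in beta, delta and zeta, which share one charge and differ in time.

* which of these there is most of at the end, counted by the substrate in it, beta (solvolysis product / substrate / other capture product / target)
* which of these there is most of at the end, counted by the substrate in it, delta (solvolysis product / substrate / other capture product / target)
* which of these there is most of at the end, counted by the substrate in it, zeta (solvolysis product / substrate / other capture product / target)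
* the largest of these amounts at the end, in percent of the substrate charged, beta
* the largest of these amounts at the end, in percent of the substrate charged, delta
* the largest of these amounts at the end, in percent of the substrate charged, zeta

all flasks: substrate 0.050 M

| flask | first nucleophile | second nucleophile | protic impurity | remark | time |
|---|---|---|---|---|---|
| east | 1.3 equiv | 1.3 equiv | 0.050 M | run made earlier |  |
| north | 2 equiv | 1.3 equiv | 0.050 M | run made earlier |  |
| west | 0.90 equiv | 0.65 equiv | 0.050 M | run made earlier |  |
| beta | 0.900 equiv | 1.30 equiv | 0.0500 M |  | 30 min |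
| delta | 0.900 equiv | 1.30 equiv | 0.0500 M |  | 45 min |
| zeta | 0.900 equiv | 1.30 equiv | 0.0500 M |  | 68 min |

- a reading of substrate is of its free form alone

| run | time / min | substrate / % | other capture product / % | target / % | solvolysis product / % |
|---|---|---|---|---|---|
| east | 1.33 | 54.4 | 10.5 | 2.9 | 0.8 |
| east | 4.00 | 18.9 | 22.4 | 6.9 | 1.9 |
| east | 6.00 | 9.4 | 24.7 | 6.7 | 2.5 |
| east | 10.0 | 2.9 | 27.6 | 6.7 | 4.5 |
| east | 15.0 | 4.4 | 29.8 | 5.9 | 1.1 |
| east | 20.0 | 1.2 | 30.6 | 9.0 | 1.9 |
| east | 25.0 | 4.9 | 32.3 | 10.4 | 2.3 |
| north | 2.00 | 40.7 | 13.6 | 6.2 | 0.1 |
| north | 3.00 | 27.6 | 15.2 | 6.2 | 1.6 |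
| north | 4.00 | 19.4 | 18.4 | 8.5 | 1.2 |
| north | 6.00 | 9.2 | 20.8 | 9.8 | 2.5 |
| north | 10.0 | 3.3 | 26.4 | 9.6 | 2.2 |
| north | 15.0 | 5.9 | 26.5 | 10.2 | 3.2 |
| north | 25.0 | 2.2 | 29.1 | 12.8 | 2.3 |
| west | 5.00 | 13.8 | 19.3 | 7.5 | 2.6 |
| west | 10.0 | 4.0 | 23.0 | 9.7 | 5.1 |
| west | 15.0 | 4.1 | 23.2 | 10.4 | 5.2 |
| west | 20.0 | 2.0 | 24.7 | 10.3 | 5.4 |
| west | 25.0 | 4.0 | 26.9 | 9.8 | 7.4 |

(scatter of a reading: 1 percentage point)

East is the nearest run, with the same second nucleophile charge as these flasks, so read its table row against row. The reading c(substrate) falls from 54.4 % at 1.33 min to 2.9 % at 10.0 min, and from there it stays between 1.2 % and 4.9 %, a floor as far as readings good to 1 percentage point can show one. Yet at 25.0 min the four columns add to 49.9 %, about half of the charge, so the rest stands in a form these columns do not read.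

Now look down the other capture column, which keeps climbing on that floor, from 27.6 % at 10.0 min to 32.3 % at 25.0 min. That is 0.00313 min⁻¹ as a fraction of the charge, the late gain: the other capture product added per minute once the substrate reading has reached its floor. It is a reading, with the scatter of 1 point at each end.

My own reckoning extends this line from the last east reading, leaving uncorrected that these flasks carry 0.900 equiv of first nucleophile against 1.3 equiv in east. It gives 33.9 % at 30 min, 38.6 % at 45 min and 45.8 % at 68 min. The other columns at 25.0 min stand at 10.4 % or less, so I name other capture product the largest in beta, delta and zeta.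

The forecast differs from this in beta and delta. It gives substrate at 53.5 % for beta, substrate at 48.5 % for delta, and other capture product at 44 % for zeta, on the ground of “Counting bound plus free substrate”.

    second nucleophile + intermediate → other capture product (k = 18.0 M⁻¹ s⁻¹)
    first nucleophile + protic impurity → quenched reagent (k = 0.0130 M⁻¹ s⁻¹)
    first nucleophile + intermediate → target (k = 5.30 M⁻¹ s⁻¹)
    substrate → intermediate (k = 0.00260 s⁻¹)
    substrate ⇌ dormant form (K = 13.0, k = 0.00480 s⁻¹)
    intermediate → solvolysis product (k = 0.110 s⁻¹)

In beta other capture product leads at 35.7 %, in delta other capture product at 40.4 %, and in zeta other capture product at 46.6 %. At 30.0 min in beta the dormant form, the substrate's resting state, held 50.9 % while free substrate stood at 2.59 %. From beta at 30.0 min to zeta at 68.0 min, two flasks of one charge, the dormant form went down to 38.2 % while other capture product went up by 0.00287 min⁻¹ as a fraction of the charge, beside the late gain of 0.00313 min⁻¹ read in east. Carried from the east reading at 10.0 min to 12 min, the late gain gives 28.2 %, and that earlier reading of beta holds 29.5 % of other capture product.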